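**Retrosynthetic overview**

1. Target 17 comes from selective bis-isobutyrylation of triol 15, which comes from acid unmasking of arene 14 (acetonide and Me3Si ether).
2. Arene 14 is disconnected across the benzene ring at C2-C3 and C1-C6 into 4-methyl-2H-pyran-2-one 6 and methoxyalkyne 12, joined by Diels-Alder cycloaddition and loss of CO2.
3. Feature used: arene C1 (carbinol-bearing) and C2 (OMe-bearing) are neighbours and are delivered as the two carbons of a methoxyalkyne that already carries the quaternary carbinol carbon. Arene C3 to C6, with the methyl on C4, are the diene carbons C3 to C6 of the pyranone.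
4. Pyranone 6 comes from ethyl 3-methylbut-2-enoate 1 and diethyl oxalate 2 (gamma-Claisen condensation, lactonization, decarboxylation). Alkyne 12 comes from ketone 8 and lithium methoxyacetylide made from chloroacetal 7, followed by O-silylation.
5. Ring order: pyranone ring (step 2), then the benzene ring (step 6). The dioxane ring is bought with 8 and opened in step 7.

Key step: step 6

Remark on the chemistry: the target has no stereocentre. Ketone 8 is taken as purchasable, and the 1,3-diol is carried as its acetonide with the isobutyrates installed last, because a tertiary lithium alkoxide flanked by two acyloxymethyl groups would be open to acyl shift.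

**Route**

Step 1
Reactants: 1 ethyl 3-methylbut-2-enoate; 2 diethyl oxalate
Product: 3 potassium (2Z,4Z)-1,6-diethoxy-4-methyl-1,6-dioxohexa-2,4-dien-2-olate (drawn as the cyclization-competent isomer; the geometry of the delocalized dienolate is mobile)
Conditions: KOEt, Et2O/EtOH, 0 °C to rt; salt collected by filtration
Reagents that add atoms: potassium ethoxide, CC[O-].[K+]
Why: Vinylogous (gamma) Claisen condensation, in which the extended dienolate of 1 is acylated at the gamma-methyl by non-enolizable diethyl oxalate and the equilibrium is drawn over by precipitation of the fully conjugated potassium dienolate.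

Step 2
Reactants: 3 potassium (2Z,4Z)-1,6-diethoxy-4-methyl-1,6-dioxohexa-2,4-dien-2-olate
Product: 5 4-methyl-2-oxo-2H-pyran-6-carboxylic acid, via ethyl pyranonecarboxylate 4 (not isolated)
Conditions: conc. HCl, 100 °C
Reagents that add atoms: water, O
Why: Acid liberates the dienol, whose hydroxyl lactonizes onto the cis-disposed ester (6-exo-trig closure of the pyranone ring, the diene geometry equilibrating in hot acid), and the remaining ethyl ester is then hydrolysed under the same conditions.

Step 3
Reactants: 5 4-methyl-2-oxo-2H-pyran-6-carboxylic acid
Product: 6 4-methyl-2H-pyran-2-one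
Conditions: Cu powder, neat, 230-270 °C, reduced pressure, product distilled as it forms
Reagents that add atoms: none
Why: Copper-promoted thermal protodecarboxylation of a carboxylic acid placed alpha to the ring oxygen of a 2-pyranone, with the volatile product leaving the hot zone by distillation.

Step 4
Reactants: 7 2-chloro-1,1-dimethoxyethane (chloroacetaldehyde dimethyl acetal); 8 2,2-dimethyl-1,3-dioxan-5-one
Product: 11 5-(methoxyethynyl)-2,2-dimethyl-1,3-dioxan-5-ol, via lithium methoxyacetylide 9 (not isolated), via lithium carbinolate 10 (not isolated)
Conditions: Et2NH, n-BuLi (3 equiv each), THF, 0 °C; 7, 0 °C; then 8, -78 to -30 °C; H2O quench, chromatography on Et3N-deactivated silica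
Reagents that add atoms: none
Why: Lithium diethylamide eliminates MeOH and then HCl from 7 and deprotonates the resulting methoxyacetylene, and the slim lithium acetylide then undergoes 1,2-addition to the unhindered, ester-free ketone 8 at low temperature, a neutral aqueous quench sparing the acid-labile ynol ether.

Step 5
Reactants: 11 5-(methoxyethynyl)-2,2-dimethyl-1,3-dioxan-5-ol
Product: 12 5-(methoxyethynyl)-2,2-dimethyl-5-(trimethylsilyloxy)-1,3-dioxane
Conditions: Me3SiCl, imidazole, DMF, 0 °C to rt
Reagents that add atoms: chlorotrimethylsilane, C[Si](C)(C)Cl
Why: Imidazole-assisted O-silylation, in which the small Me3Si group reaches the tertiary propargylic hydroxyl and the buffered medium avoids Meyer-Schuster rearrangement of the ynol ether carbinol.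

Step 6
Reactants: 6 4-methyl-2H-pyran-2-one; 12 5-(methoxyethynyl)-2,2-dimethyl-5-(trimethylsilyloxy)-1,3-dioxane
Product: 14 5-(2-methoxy-4-methylphenyl)-2,2-dimethyl-5-(trimethylsilyloxy)-1,3-dioxane, via bridged lactone 13 (not isolated)
Conditions: 6 (3 equiv), o-xylene (about 2 M), K2CO3 (5 mol %, suspended), BHT (cat.), sealed tube, 150-170 °C, -CO2
Reagents that add atoms: none
Why: Pyranone 6 serves as the electron-poor diene and ynol ether 12 as the electron-rich dienophile in a Diels-Alder reaction with inverse electron demand, where bond formation should be asynchronous, the alkyne carbon remote from oxygen (the one carrying the dioxanyl group) engaging pyranone C6 ahead of closure between the methoxy-bearing carbon and pyranone C3 to give bridged lactone 13. Cycloreversion of 13 with loss of CO2 is fast at this temperature and irreversible, so the benzene ring is closed by an intermolecular [4+2] cycloaddition that forms arene bonds C2-C3 and C1-C6 and is then aromatized by retro-[4+2] extrusion. The closest known reaction type is the thermal benzannulation of 2-pyranones with ynamines and alkoxyalkynes, where most pyranones carry an acceptor group, while unactivated pyranones are known to need about 150-200 °C with other alkynes, which is why forcing conditions and excess 6 are chosen. No stereocentre is created, because the two bridgehead centres of racemic 13 are erased on aromatization. The step needs regioselectivity, since the reversed orientation would give the 2-methoxy-5-methylphenyl isomer, and this is secured by the match between the oxygen-polarized alkyne and the electrophilic C6 terminus of the dienoate, helped by C5 and C6 carrying only hydrogen next to the bulky alkyne terminus. The methyl ynol ether has no hydrogen placed for retro-ene loss of ketene and the silyl ether blocks Meyer-Schuster rearrangement, so 12 should tolerate the heating.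

Step 7
Reactants: 14 5-(2-methoxy-4-methylphenyl)-2,2-dimethyl-5-(trimethylsilyloxy)-1,3-dioxane
Product: 15 2-(2-methoxy-4-methylphenyl)propane-1,2,3-triol
Conditions: AcOH/THF/H2O (3:1:1), 40 °C
Reagents that add atoms: none
Why: Mild aqueous acid hydrolyses the isopropylidene acetal and the trimethylsilyl ether together, while the tertiary benzylic C-O bond, deactivated inductively by two beta-oxygens, should not ionize in such weak acid.

Step 8
Reactants: 15 2-(2-methoxy-4-methylphenyl)propane-1,2,3-triol; 16 2-methylpropanoyl chloride (isobutyryl chloride)
Product: 17 2-hydroxy-2-(2-methoxy-4-methylphenyl)propane-1,3-diyl bis(2-methylpropanoate)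
Conditions: 16 (2.2 equiv), pyridine, CH2Cl2, -20 to 0 °C
Reagents that add atoms: none
Why: Acylation with an acid chloride and pyridine (nucleophilic acyl substitution) takes the two primary hydroxyls and leaves the hindered tertiary benzylic hydroxyl free in the absence of a stronger acyl-transfer catalyst; the two arms are identical, so no selectivity between them is required.

**Compound list**

1 | ethyl 3-methylbut-2-enoate | CCOC(=O)C=C(C)C | starting material
2 | diethyl oxalate | CCOC(=O)C(=O)OCC | starting material
3 | potassium (2Z,4Z)-1,6-diethoxy-4-methyl-1,6-dioxohexa-2,4-dien-2-olate | CCOC(=O)/C([O-])=C/C(C)=C\C(=O)OCC.[K+] | intermediate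
4 | ethyl 4-methyl-2-oxo-2H-pyran-6-carboxylate | CCOC(=O)C1=CC(C)=CC(=O)O1 | intermediate
5 | 4-methyl-2-oxo-2H-pyran-6-carboxylic acid | OC(=O)C1=CC(C)=CC(=O)O1 | intermediate
6 | 4-methyl-2H-pyran-2-one | CC1=CC(=O)OC=C1 | intermediate
7 | 2-chloro-1,1-dimethoxyethane (chloroacetaldehyde dimethyl acetal) | COC(CCl)OC | starting material
8 | 2,2-dimethyl-1,3-dioxan-5-one | CC1(C)OCC(=O)CO1 | starting material
9 | lithium methoxyacetylide | [Li+].[C-]#COC | intermediate
10 | lithium 5-(methoxyethynyl)-2,2-dimethyl-1,3-dioxan-5-olate | [Li+].[O-]C1(C#COC)COC(C)(C)OC1 | intermediate
11 | 5-(methoxyethynyl)-2,2-dimethyl-1,3-dioxan-5-ol | COC#CC1(O)COC(C)(C)OC1 | intermediate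
12 | 5-(methoxyethynyl)-2,2-dimethyl-5-(trimethylsilyloxy)-1,3-dioxane | COC#CC1(O[Si](C)(C)C)COC(C)(C)OC1 | intermediate
13 | 6-[2,2-dimethyl-5-(trimethylsilyloxy)-1,3-dioxan-5-yl]-5-methoxy-8-methyl-2-oxabicyclo[2.2.2]octa-5,7-dien-3-one (racemic, one enantiomer drawn; the two bridgehead CH centres are fixed relative to each other by the bicycle) | O=C1O[C@@H]2C=C(C)[C@H]1C(OC)=C2C3(O[Si](C)(C)C)COC(C)(C)OC3 | intermediate
14 | 5-(2-methoxy-4-methylphenyl)-2,2-dimethyl-5-(trimethylsilyloxy)-1,3-dioxane | COc1cc(C)ccc1C1(O[Si](C)(C)C)COC(C)(C)OC1 | intermediate
15 | 2-(2-methoxy-4-methylphenyl)propane-1,2,3-triol | COc1cc(C)ccc1C(O)(CO)CO | intermediate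
16 | 2-methylpropanoyl chloride (isobutyryl chloride) | CC(C)C(Cl)=O | starting material
17 | 2-hydroxy-2-(2-methoxy-4-methylphenyl)propane-1,3-diyl bis(2-methylpropanoate) | COc1cc(C)ccc1C(O)(COC(=O)C(C)C)COC(=O)C(C)C | target

**Step count**

Total steps: 8. Longest linear sequence: 6 steps (steps 1, 2, 3, 6, 7, 8 from compound 1); the alkyne branch (steps 4 and 5) joins at step 6.

**Steps most likely to fail**

1. Step 6. The cycloaddition of the unactivated pyranone may be so slow that thermal oligomerization of the ynol ether or dimerization of the pyranone outruns it, and the regiochemical preference may erode at the temperature needed. The fallback forms the aryl-carbinol bond by organolithium addition; it sets out from ketone 8 and comes back at triol 15. Purchased 1-bromo-2-methoxy-4-methylbenzene F1 is treated with n-BuLi in THF at -78 °C (bromine-lithium exchange) to give (2-methoxy-4-methylphenyl)lithium F2. This adds to 8 at -78 °C to give lithium 5-(2-methoxy-4-methylphenyl)-2,2-dimethyl-1,3-dioxan-5-olate F3, and aqueous quench gives 5-(2-methoxy-4-methylphenyl)-2,2-dimethyl-1,3-dioxan-5-ol F4. The aqueous acetic acid conditions of step 7 then remove the acetonide to give 15, and step 8 follows unchanged.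

2. Step 4. The elimination cascade may stop short or leave amide base and lithium methoxide in solution, so that enolization or self-condensation of ketone 8 competes with acetylide addition. The fallback separates alkyne formation from the addition; it sets out from chloroacetal 7 and comes back at lithium acetylide 9. Treatment of 7 with NaNH2 in liquid NH3 at -33 °C should give sodium methoxyacetylide F5. After evaporation of the NH3, cold saturated aqueous NaCl liberates methoxyacetylene (methoxyethyne) F6, which is distilled and dried. Deprotonation with n-BuLi in THF at -78 °C then gives 9 free of amine and methoxide, and the addition to 8 proceeds as in step 4.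

3. Step 5. The free carbinol 11 may undergo acid-triggered Meyer-Schuster rearrangement during isolation, or silylation of the hindered hydroxyl may lag behind decomposition. The fallback avoids the free alcohol altogether; it sets out from lithium carbinolate 10 in the flask of step 4 and comes back at 12. Excess Me3SiCl (enough to consume the lithium methoxide and diethylamine as well) is added at -78 °C and the mixture is warmed to rt, so that the alkoxide is silylated directly. No new compound is made on this path.

**Further compounds**

F1 | step 6 | 1-bromo-2-methoxy-4-methylbenzene | COc1cc(C)ccc1Br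
F2 | step 6 | (2-methoxy-4-methylphenyl)lithium | [Li]c1ccc(C)cc1OC
F3 | step 6 | lithium 5-(2-methoxy-4-methylphenyl)-2,2-dimethyl-1,3-dioxan-5-olate | [Li+].[O-]C1(COC(C)(C)OC1)c1ccc(C)cc1OC
F4 | step 6 | 5-(2-methoxy-4-methylphenyl)-2,2-dimethyl-1,3-dioxan-5-ol | COc1cc(C)ccc1C1(O)COC(C)(C)OC1
F5 | step 4 | sodium methoxyacetylide | [Na+].[C-]#COC
F6 | step 4 | methoxyacetylene (methoxyethyne) | COC#C
F0 | step 5 | none | none
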